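A flat tail in a run tempts you to say that partner was taken up by substrate. The alder run forbids that. Its substrate lost 0.504 M, and even two partners for each substrate take 1.01 M, less than the 1.7 M charged.

| flask | substrate | partner | remark | time |
|---|---|---|---|---|
| maple | 0.80 M | 0.53 M | run made earlier |  |
| alder | 0.80 M | 1.7 M | run made earlier |  |
| theta | 0.80 M | 0.640 M |  | 2.5 min |
| beta | 0.80 M | 2.00 M |  | 2.5 min |
| gamma | 0.80 M | 1.60 M |  | 2.5 min |

- maple (time / s: other mono adduct / %, single product / %, substrate / %): 20.0: 12, 6, 73; 40.0: 13, 7, 74; 50.0: 18, 7, 73; 80.0: 16, 2, 74; 120: 16, 9, 75
- alder (time / s: other mono adduct / %, single product / %, substrate / %): 10.0: 28, 5, 47; 15.0: 31, 6, 41; 25.0: 32, 3, 38; 40.0: 28, 4, 37; 60.0: 31, 3, 34; 120: 32, 6, 37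

(standard deviation of a reading: 1.5 percentage points)

- the numbers in the tables scatter by 1.5 percentage points (one standard deviation)

* which of these holds the largest part of the substrate at the end of theta (double product / single product / other mono adduct / substrate)
* which of these holds the largest part of the substrate at the end of beta (double product / single product / other mono adduct / substrate)
* which of these holds the largest part of the substrate at the end of gamma (double product / single product / other mono adduct / substrate)
* final other mono adduct in theta, as a percentage of the substrate charged

Here is my own reckoning, built up for theta one process at a time, in fractions of the charge. First take the main step: one partner per substrate, with partner as the limiting reagent. That converts 80.0% of the substrate. An even split between the two mono adducts is the zero of the scale, so other mono adduct stands at 40.0%.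

Now add a loss of partner by itself, which the alder sum suggests. If that loss is first order, substrate sees a fixed dose in proportion to the partner charge. Define the dose coefficient as the logarithm of charged over remaining substrate, per molar of partner charged 0.585 /M. That value comes from the alder run, and the maple run reads 0.543 /M. I then reckon that theta keeps 68.8% of its substrate, and the even split falls to 15.6%.

Last come the mono adducts' further fates. In the last maple reading, other mono adduct is 0.640 of the substrate lost, so I reckon 20.0% for theta. The last alder reading gives 0.508, with 25.0% unread. For gamma I reckon 39.2% substrate against 30.9% other mono adduct, so I call substrate. For beta I reckon 31.0% against 35.0%. The remaining 33.9% includes single product, so I call other mono adduct, narrowly.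

The forecast uses the same picture: “The partner (or its activity) seems to die off, giving a fixed reaction "dose" proportional to its charge”. It names substrate for theta, double product for beta at 34%, and substrate for gamma. It gives 19% for n, from 16.5% to 21.5%. On beta it differs from my call.

The flasks give substrate for theta, other mono adduct for beta and substrate for gamma, with n at 17.0% in theta.

    substrate + partner → single product (k = 0.0390 /M/s)
    substrate + partner → other mono adduct (k = 0.0550 /M/s)
    partner + single product → double product (k = 0.00910 /M/s)
    partner + other mono adduct → double product (k = 0.0290 /M/s)
    partner → decomposed reagent (k = 0.0840 /s)
    partner + single product → over-reaction product (k = 0.420 /M/s)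

Theta keeps 69.2% substrate against the reckoned 68.8%. Beta holds 9.28% double product and 26.1% over-reaction product. Now take the neighbour of theta charged with 2.6 M of partner. The dose coefficient leaves 21.8% substrate there, and that flask holds 17.3%. Its largest part is other mono adduct, at 34.6%.

The earlier runs and the new flask are calculated with constants of no real substance, and the scatter is random.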